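**Retrosynthetic overview**

1. The strategy rests on the benzene ring (C4a, C5, C6, C7, C8, C8a), which is a hydroquinone monoether. O1 on C8a is para to the C6 hydroxyl, C8 carries the methyl group, and C4a carries C4 of the fused dihydropyran ring (O1, C2, C3, C4, C4a, C8a). An alkenyl(alkoxy)carbene chromium complex, an alkyne and one CO assemble exactly this array.
2. Late disconnections: the C13' acid comes from the E-allylic alcohol. The C5'–C6' bond comes from alkylation of an 8-silyloxygeranyl phenyl sulfone with the chroman C5' allylic bromide, followed by reductive desulfonylation.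
3. Key disconnection: C8a–C4a, C5–C6 and C6–C7 are cut together, which opens both rings to an acyclic isopropenyl(tert-alkoxy)carbene chromium complex whose alkoxy group carries a but-3-ynyl arm. In the forward direction the dihydropyran ring closes first (alkyne insertion) and the benzene ring second (electrocyclisation), in one operation.
4. The carbene complex comes from 2-bromopropene, Cr(CO)6 and a tertiary alkynol. The alkynol is made from (R)-linalool (vinyl group → CH2CH2C≡CH), and its carbinol carbon becomes C2 without ever being disturbed.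

Key step: step 8

Assumption: commercial (R)-(−)-linalool of high enantiomeric purity is used, since its C3 is the only source of C2. Atom labels follow chroman numbering (O1, C2–C8a), with C1'–C13' along the side chain.

**Route**

Step 1
Reactants: 1 (R)-linalool
Product: 2 triethyl{[(3R)-3,7-dimethylocta-1,6-dien-3-yl]oxy}silane
Conditions: Et3SiCl, imidazole, DMAP (cat.), DMF, rt
Reagents that add atoms: chlorotriethylsilane, CC[Si](Cl)(CC)CC
Why: O-silylation of the tertiary alcohol touches no bond at the stereocentre, and it stops the γ-alkoxide from closing an oxetane once the chain end carries a leaving group in steps 3 and 4.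

Step 2
Reactants: 2 triethyl{[(3R)-3,7-dimethylocta-1,6-dien-3-yl]oxy}silane
Product: 4 (3R)-3,7-dimethyl-3-(triethylsilyloxy)oct-6-en-1-ol, via B-alkyl-9-BBN adduct 3 (not isolated)
Conditions: 9-BBN, THF, 0 °C → rt; then NaOH, H2O2, 0 °C → rt
Reagents that add atoms: 9-borabicyclo[3.3.1]nonane, B1C2CCCC1CCC2 (its atoms are held only by 3); hydrogen peroxide, OO
Why: In this hydroboration–oxidation the bulky 9-BBN should add anti-Markovnikov to the monosubstituted vinyl group much faster than to the trisubstituted alkene, and the quaternary stereocentre takes no part.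

Step 3
Reactants: 4 (3R)-3,7-dimethyl-3-(triethylsilyloxy)oct-6-en-1-ol
Product: 5 triethyl{[(3R)-1-iodo-3,7-dimethyloct-6-en-3-yl]oxy}silane
Conditions: I2, PPh3, imidazole, CH2Cl2, 0 °C → rt
Reagents that add atoms: iodine, II
Why: Appel-type iodination of a primary alcohol proceeds through the alkoxyphosphonium salt under buffered conditions that spare the silyl ether and the alkene.

Step 4
Reactants: 5 triethyl{[(3R)-1-iodo-3,7-dimethyloct-6-en-3-yl]oxy}silane; 6 lithium acetylide–ethylenediamine complex, LiC≡CH·H2NCH2CH2NH2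
Product: 7 triethyl{[(5R)-5,9-dimethyldec-8-en-1-yn-5-yl]oxy}silane
Conditions: DMSO/THF, 0 °C → rt
Reagents that add atoms: none
Why: SN2 alkylation of acetylide by an unhindered primary iodide in a dipolar aprotic medium adds the two carbons that later become C4a and C5.

Step 5
Reactants: 7 triethyl{[(5R)-5,9-dimethyldec-8-en-1-yn-5-yl]oxy}silane
Product: 8 (5R)-5,9-dimethyldec-8-en-1-yn-5-ol
Conditions: Bu4NF, THF, rt
Reagents that add atoms: none
Why: Fluoride-induced desilylation cleaves only the Si–O bond, so the carbinol C–O bond and its configuration are retained.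

Step 6
Reactants: 9 2-bromopropene; 10 chromium hexacarbonyl
Product: 13 tetramethylammonium pentacarbonyl(2-methylprop-2-enoyl)chromate, via prop-1-en-2-yllithium 11 (not isolated), via lithium acylchromate 12 (not isolated)
Conditions: t-BuLi (2 equiv), Et2O, −78 °C; Cr(CO)6, Et2O, −78 °C → rt; Me4NBr, H2O, rt
Reagents that add atoms: tert-butyllithium, [Li]C(C)(C)C (its lithium is held only by 11 and 12); tetramethylammonium bromide, C[N+](C)(C)C.[Br-]
Why: This is the first half of the Fischer carbene synthesis, in which bromine–lithium exchange and addition of the alkenyllithium to a CO ligand give the acylmetalate, and cation exchange makes it an isolable salt.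

Step 7
Reactants: 13 tetramethylammonium pentacarbonyl(2-methylprop-2-enoyl)chromate; 8 (5R)-5,9-dimethyldec-8-en-1-yn-5-ol
Product: 15 pentacarbonyl{[(5R)-5,9-dimethyldec-8-en-1-yn-5-yl]oxy(prop-1-en-2-yl)methylidene}chromium, via pivaloyloxycarbene complex 14 (not isolated)
Conditions: 13 (2 equiv), t-BuCOCl, CH2Cl2, −40 °C; then 8, −40 → 0 °C; cold aq. NaHCO3, rapid filtration through neutral Al2O3
Reagents that add atoms: pivaloyl chloride, CC(C)(C)C(=O)Cl (its acyl group is held only by 14)
Why: Proposed new method: O-acylation of the acylchromate gives the mixed-anhydride-like complex 14, whose carbene carbon is strongly electrophilic; addition of the hydroxyl oxygen of 8 and loss of pivalate should place the alkoxy group on that carbon without breaking the carbinol C–O bond, so the configuration is kept. The closest known reaction type is the alcoholysis of acyloxycarbene chromium complexes by primary and hindered secondary (menthol-type) alcohols; a tertiary alcohol has not been shown. The case for it rests on the longer-lived pivaloyloxy complex, the excess of 14, and the known stability of cyclic 2-oxacycloalkylidene chromium complexes whose oxygen sits on a fully substituted carbon.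

Step 8
Reactants: 15 pentacarbonyl{[(5R)-5,9-dimethyldec-8-en-1-yn-5-yl]oxy(prop-1-en-2-yl)methylidene}chromium
Product: 17 (2R)-2,8-dimethyl-2-(4-methylpent-3-en-1-yl)chroman-6-ol, via tricarbonylchromium arene complex 16 (not isolated)
Conditions: THF (0.005 M), 55 °C, Ar; then air, Et2O, rt
Reagents that add atoms: none
Why: Proposed new method: thermal loss of a cis CO ligand frees a site for the tethered alkyne, which inserts into the Cr=C bond with its inner carbon bonding to the carbene carbon (C4a–C8a); migration of one CO onto the new carbene carbon gives a chromium-bound dienylketene (C5–C6), and 6π electrocyclisation onto the isopropenyl CH2 (C6–C7) followed by enolisation should deliver the phenol as complex 16, from which air removes the metal. The closest known reaction type is the intramolecular Dötz benzannulation of aryl- and heteroaryl(alkynyloxy)carbene chromium complexes with primary alkoxy tethers; an alkenylcarbene with a tertiary alkoxy tether is untried, and the argument for it is that alkenyl(alkoxy)chromium carbenes are the class most faithful to phenol formation and that the two substituents on C2 favour the folded conformer. The dihydropyran ring closes in the insertion event as a 6-exo-dig closure (O1, C2, C3, C4, C4a, C8a), and the benzene ring closes in the disrotatory 6π electrocyclisation of the dienylketene. Because the new six-membered ring holds C4 and O1 cis across C4a=C8a, the ketene carbon and the isopropenyl group are necessarily cis, which is the geometry the electrocyclisation needs. No stereocentre is formed and none of the four bonds at C2 is touched, so the R configuration of 8 is carried through. The step needs reversed alkyne orientation (secured by the three-carbon tether), intramolecular rather than intermolecular insertion (secured by high dilution) and reaction at the alkyne rather than the trisubstituted alkene (the alkyne is by far the better ligand), while an acid-free ether solvent and moderate temperature guard the tertiary C2–O1 bond against ionisation.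

Step 9
Reactants: 17 (2R)-2,8-dimethyl-2-(4-methylpent-3-en-1-yl)chroman-6-ol
Product: 18 {[(2R)-2,8-dimethyl-2-(4-methylpent-3-en-1-yl)chroman-6-yl]oxy}triisopropylsilane
Conditions: i-Pr3SiCl, imidazole, DMF, rt
Reagents that add atoms: chlorotriisopropylsilane, CC(C)[Si](Cl)(C(C)C)C(C)C
Why: O-silylation of the unhindered C6 phenol gives a robust aryl silyl ether that should survive the oxidants, the carbanion and the hydride used in later steps.

Step 10
Reactants: 18 {[(2R)-2,8-dimethyl-2-(4-methylpent-3-en-1-yl)chroman-6-yl]oxy}triisopropylsilane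
Product: 19 (2E)-5-[(2R)-2,8-dimethyl-6-(triisopropylsilyloxy)chroman-2-yl]-2-methylpent-2-en-1-ol
Conditions: SeO2 (cat.), t-BuOOH, salicylic acid (cat.), CH2Cl2, 0 °C → rt
Reagents that add atoms: selenium dioxide, O=[Se]=O; tert-butyl hydroperoxide, CC(C)(C)OO
Why: Riley-type allylic oxidation (ene reaction, then 2,3-sigmatropic shift) of a gem-dimethyl trisubstituted alkene selectively oxidises the E-methyl group, which sets the E geometry of C3'=C4'.

Step 11
Reactants: 19 (2E)-5-[(2R)-2,8-dimethyl-6-(triisopropylsilyloxy)chroman-2-yl]-2-methylpent-2-en-1-ol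
Product: 20 {[(2R)-2-[(3E)-5-bromo-4-methylpent-3-en-1-yl]-2,8-dimethylchroman-6-yl]oxy}triisopropylsilane
Conditions: CBr4, PPh3, CH2Cl2, 0 °C
Reagents that add atoms: carbon tetrabromide, BrC(Br)(Br)Br
Why: The Appel bromination of a primary allylic alcohol runs under neutral conditions by SN2 displacement, so neither allylic transposition nor E/Z erosion is expected.

Step 12
Reactants: 21 geranyl bromide
Product: 22 geranyl phenyl sulfone, {[(2E)-3,7-dimethylocta-2,6-dien-1-yl]sulfonyl}benzene
Conditions: PhSO2Na, DMF, rt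
Reagents that add atoms: sodium benzenesulfinate, [Na+].[O-]S(=O)c1ccccc1
Why: SN2 S-alkylation of the sulfinate by the primary allylic bromide keeps the E geometry that becomes C7'=C8'.

Step 13
Reactants: 22 geranyl phenyl sulfone
Product: 23 (2E,6E)-2,6-dimethyl-8-(phenylsulfonyl)octa-2,6-dien-1-ol
Conditions: SeO2 (cat.), t-BuOOH, CH2Cl2, 0 °C → rt
Reagents that add atoms: selenium dioxide, O=[Se]=O; tert-butyl hydroperoxide, CC(C)(C)OO
Why: In this Riley-type allylic oxidation the sulfone deactivates the proximal alkene, so the terminal gem-dimethyl alkene reacts at its E-methyl group and sets the E geometry of C11'=C12'.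

Step 14
Reactants: 23 (2E,6E)-2,6-dimethyl-8-(phenylsulfonyl)octa-2,6-dien-1-ol
Product: 24 tert-butyl{[(2E,6E)-2,6-dimethyl-8-(phenylsulfonyl)octa-2,6-dien-1-yl]oxy}dimethylsilane
Conditions: t-BuMe2SiCl, imidazole, CH2Cl2, rt
Reagents that add atoms: tert-butylchlorodimethylsilane, CC(C)(C)[Si](C)(C)Cl
Why: O-silylation of the primary alcohol removes the acidic proton before carbanion formation, and it keeps the allylic oxygen from being activated by boron and palladium in step 16.

Step 15
Reactants: 24 tert-butyl{[(2E,6E)-2,6-dimethyl-8-(phenylsulfonyl)octa-2,6-dien-1-yl]oxy}dimethylsilane; 20 {[(2R)-2-[(3E)-5-bromo-4-methylpent-3-en-1-yl]-2,8-dimethylchroman-6-yl]oxy}triisopropylsilane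
Product: 26 (2R)-2-[(3E,7E,11E)-13-(tert-butyldimethylsilyloxy)-4,8,12-trimethyl-6-(phenylsulfonyl)trideca-3,7,11-trien-1-yl]-2,8-dimethyl-6-(triisopropylsilyloxy)chroman (both C6' epimers), via lithiated sulfone 25 (not isolated)
Conditions: n-BuLi, THF/DMPU, −78 °C; then 20, −78 → −20 °C
Reagents that add atoms: n-butyllithium, [Li]CCCC (its lithium is held only by 25)
Why: The α-sulfonyl carbanion attacks the primary allylic bromide by SN2 to form C5'–C6', and the new C6' stereocentre needs no control because step 16 removes it.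

Step 16
Reactants: 26 the C6' sulfone
Product: 27 (2R)-2-[(3E,7E,11E)-13-(tert-butyldimethylsilyloxy)-4,8,12-trimethyltrideca-3,7,11-trien-1-yl]-2,8-dimethyl-6-(triisopropylsilyloxy)chroman
Conditions: LiEt3BH, PdCl2(dppp) (cat.), THF, 0 °C
Reagents that add atoms: none
Why: In this palladium-catalysed hydride desulfonylation of an allylic sulfone, zerovalent palladium (formed in situ from the divalent precatalyst) ionises C6'–S to a π-allyl complex, and hydride is delivered to the less substituted terminus C6', so C7'=C8' should stay in place and stay E.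

Step 17
Reactants: 27 the bis-silyl ether
Product: 28 (2E,6E,10E)-13-[(2R)-2,8-dimethyl-6-(triisopropylsilyloxy)chroman-2-yl]-2,6,10-trimethyltrideca-2,6,10-trien-1-ol
Conditions: PPTS (cat.), MeOH, rt
Reagents that add atoms: none
Why: Acid-catalysed methanolysis cleaves a primary alkyl tert-butyldimethylsilyl ether much faster than an aryl triisopropylsilyl ether, and the acid is too mild to start polyene cyclisation.

Step 18
Reactants: 28 the C13' allylic alcohol
Product: 29 (2E,6E,10E)-13-[(2R)-2,8-dimethyl-6-(triisopropylsilyloxy)chroman-2-yl]-2,6,10-trimethyltrideca-2,6,10-trienal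
Conditions: MnO2, CH2Cl2, rt
Reagents that add atoms: none
Why: MnO2 oxidation is selective for the allylic alcohol, stops at the enal and keeps the E geometry, while the protected chromanol is not attacked.

Step 19
Reactants: 29 the C13' enal
Product: 30 (2E,6E,10E)-13-[(2R)-2,8-dimethyl-6-(triisopropylsilyloxy)chroman-2-yl]-2,6,10-trimethyltrideca-2,6,10-trienoic acid
Conditions: NaClO2, NaH2PO4, 2-methyl-2-butene (large excess), t-BuOH/H2O, rt
Reagents that add atoms: sodium chlorite, [Na+].[O-]Cl=O
Why: The Pinnick oxidation converts the enal into the acid without E/Z isomerisation, and the excess scavenger takes up HOCl before it can reach the chain alkenes or the arene.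

Step 20
Reactants: 30 O-triisopropylsilyl garcinoic acid
Product: 31 garcinoic acid
Conditions: Bu4NF, THF, 0 °C; then 1 M HCl
Reagents that add atoms: none
Why: Fluoride-induced cleavage of the aryl silyl ether is fast at 0 °C and leaves the acid, the three E alkenes and C2 untouched.

**Compound list**

1 | (R)-(−)-linalool, (3R)-3,7-dimethylocta-1,6-dien-3-ol | CC(C)=CCC[C@@](C)(O)C=C | starting material
2 | triethyl{[(3R)-3,7-dimethylocta-1,6-dien-3-yl]oxy}silane | CC(C)=CCC[C@@](C)(O[Si](CC)(CC)CC)C=C | intermediate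
3 | 9-[(3S)-3,7-dimethyl-3-(triethylsilyloxy)oct-6-en-1-yl]-9-borabicyclo[3.3.1]nonane (formed in the flask) | CC(C)=CCC[C@@](C)(O[Si](CC)(CC)CC)CCB1C2CCCC1CCC2 | intermediate
4 | (3R)-3,7-dimethyl-3-(triethylsilyloxy)oct-6-en-1-ol | CC(C)=CCC[C@@](C)(O[Si](CC)(CC)CC)CCO | intermediate
5 | triethyl{[(3R)-1-iodo-3,7-dimethyloct-6-en-3-yl]oxy}silane | CC(C)=CCC[C@@](C)(O[Si](CC)(CC)CC)CCI | intermediate
6 | lithium acetylide–ethylenediamine complex, LiC≡CH·H2NCH2CH2NH2 | [Li]C#C.NCCN | starting material
7 | triethyl{[(5R)-5,9-dimethyldec-8-en-1-yn-5-yl]oxy}silane | CC(C)=CCC[C@@](C)(O[Si](CC)(CC)CC)CCC#C | intermediate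
8 | (5R)-5,9-dimethyldec-8-en-1-yn-5-ol | CC(C)=CCC[C@@](C)(O)CCC#C | intermediate
9 | 2-bromopropene | C=C(C)Br | starting material
10 | chromium hexacarbonyl, Cr(CO)6 | O=C=[Cr](=C=O)(=C=O)(=C=O)(=C=O)=C=O | starting material
11 | prop-1-en-2-yllithium (formed in the flask) | [Li]C(C)=C | intermediate
12 | lithium pentacarbonyl(2-methylprop-2-enoyl)chromate (formed in the flask) | [Li+].[O-]C(C(C)=C)=[Cr](=C=O)(=C=O)(=C=O)(=C=O)=C=O | intermediate
13 | tetramethylammonium pentacarbonyl(2-methylprop-2-enoyl)chromate | C[N+](C)(C)C.[O-]C(C(C)=C)=[Cr](=C=O)(=C=O)(=C=O)(=C=O)=C=O | intermediate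
14 | pentacarbonyl[(pivaloyloxy)(prop-1-en-2-yl)methylidene]chromium (formed in the flask) | C=C(C)C(OC(=O)C(C)(C)C)=[Cr](=C=O)(=C=O)(=C=O)(=C=O)=C=O | intermediate
15 | pentacarbonyl{[(5R)-5,9-dimethyldec-8-en-1-yn-5-yl]oxy(prop-1-en-2-yl)methylidene}chromium | C=C(C)C(O[C@@](C)(CCC#C)CCC=C(C)C)=[Cr](=C=O)(=C=O)(=C=O)(=C=O)=C=O | intermediate
16 | tricarbonyl{η6-(2R)-2,8-dimethyl-2-(4-methylpent-3-en-1-yl)chroman-6-ol}chromium, metal on either arene face (formed in the flask) | CC(C)=CCC[C@]1(C)CCc2cc(O)cc(C)c2O1.O=C=[Cr](=C=O)=C=O | intermediate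
17 | (2R)-2,8-dimethyl-2-(4-methylpent-3-en-1-yl)chroman-6-ol | CC(C)=CCC[C@]1(C)CCc2cc(O)cc(C)c2O1 | intermediate
18 | {[(2R)-2,8-dimethyl-2-(4-methylpent-3-en-1-yl)chroman-6-yl]oxy}triisopropylsilane | CC(C)=CCC[C@]1(C)CCc2cc(O[Si](C(C)C)(C(C)C)C(C)C)cc(C)c2O1 | intermediate
19 | (2E)-5-[(2R)-2,8-dimethyl-6-(triisopropylsilyloxy)chroman-2-yl]-2-methylpent-2-en-1-ol | OC/C(C)=C/CC[C@]1(C)CCc2cc(O[Si](C(C)C)(C(C)C)C(C)C)cc(C)c2O1 | intermediate
20 | {[(2R)-2-[(3E)-5-bromo-4-methylpent-3-en-1-yl]-2,8-dimethylchroman-6-yl]oxy}triisopropylsilane | BrC/C(C)=C/CC[C@]1(C)CCc2cc(O[Si](C(C)C)(C(C)C)C(C)C)cc(C)c2O1 | intermediate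
21 | geranyl bromide, (2E)-1-bromo-3,7-dimethylocta-2,6-diene | CC(C)=CCC/C(C)=C/CBr | starting material
22 | geranyl phenyl sulfone | CC(C)=CCC/C(C)=C/CS(=O)(=O)c1ccccc1 | intermediate
23 | (2E,6E)-2,6-dimethyl-8-(phenylsulfonyl)octa-2,6-dien-1-ol | OC/C(C)=C/CC/C(C)=C/CS(=O)(=O)c1ccccc1 | intermediate
24 | tert-butyl{[(2E,6E)-2,6-dimethyl-8-(phenylsulfonyl)octa-2,6-dien-1-yl]oxy}dimethylsilane | CC(C)(C)[Si](C)(C)OC/C(C)=C/CC/C(C)=C/CS(=O)(=O)c1ccccc1 | intermediate
25 | α-lithio derivative of 24 (formed in the flask) | CC(C)(C)[Si](C)(C)OC/C(C)=C/CC/C(C)=C/C([Li])S(=O)(=O)c1ccccc1 | intermediate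
26 | (2R)-2-[(3E,7E,11E)-13-(tert-butyldimethylsilyloxy)-4,8,12-trimethyl-6-(phenylsulfonyl)trideca-3,7,11-trien-1-yl]-2,8-dimethyl-6-(triisopropylsilyloxy)chroman, both C6' epimers | CC(C)(C)[Si](C)(C)OC/C(C)=C/CC/C(C)=C/C(C/C(C)=C/CC[C@]1(C)CCc2cc(O[Si](C(C)C)(C(C)C)C(C)C)cc(C)c2O1)S(=O)(=O)c1ccccc1 | intermediate
27 | (2R)-2-[(3E,7E,11E)-13-(tert-butyldimethylsilyloxy)-4,8,12-trimethyltrideca-3,7,11-trien-1-yl]-2,8-dimethyl-6-(triisopropylsilyloxy)chroman | CC(C)(C)[Si](C)(C)OC/C(C)=C/CC/C(C)=C/CC/C(C)=C/CC[C@]1(C)CCc2cc(O[Si](C(C)C)(C(C)C)C(C)C)cc(C)c2O1 | intermediate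
28 | (2E,6E,10E)-13-[(2R)-2,8-dimethyl-6-(triisopropylsilyloxy)chroman-2-yl]-2,6,10-trimethyltrideca-2,6,10-trien-1-ol | OC/C(C)=C/CC/C(C)=C/CC/C(C)=C/CC[C@]1(C)CCc2cc(O[Si](C(C)C)(C(C)C)C(C)C)cc(C)c2O1 | intermediate
29 | (2E,6E,10E)-13-[(2R)-2,8-dimethyl-6-(triisopropylsilyloxy)chroman-2-yl]-2,6,10-trimethyltrideca-2,6,10-trienal | O=C/C(C)=C/CC/C(C)=C/CC/C(C)=C/CC[C@]1(C)CCc2cc(O[Si](C(C)C)(C(C)C)C(C)C)cc(C)c2O1 | intermediate
30 | (2E,6E,10E)-13-[(2R)-2,8-dimethyl-6-(triisopropylsilyloxy)chroman-2-yl]-2,6,10-trimethyltrideca-2,6,10-trienoic acid | O=C(O)/C(C)=C/CC/C(C)=C/CC/C(C)=C/CC[C@]1(C)CCc2cc(O[Si](C(C)C)(C(C)C)C(C)C)cc(C)c2O1 | intermediate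
31 | garcinoic acid, (2E,6E,10E)-13-[(2R)-6-hydroxy-2,8-dimethylchroman-2-yl]-2,6,10-trimethyltrideca-2,6,10-trienoic acid | C/C(=C\CC/C(C)=C/CC[C@]1(C)CCc2cc(O)cc(C)c2O1)CC/C=C(\C)C(=O)O | target

**Step count**

Total steps: 20. Longest linear sequence: 16 (steps 1–5, 7–11 and 15–20).

**Three steps most likely to fail**

Step 7 (Proposed new method).
- What may go wrong: the hindered tertiary hydroxyl may add to the carbene carbon too slowly, so the acyloxycarbene decays before the exchange takes place. The liberated carboxylic acid may also promote ionisation of the new tertiary C–O bond.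
- Fallback: this uses known chemistry, sets out from 7 and 10, and comes back at 17.
- Carbene partner: (E)-1-bromopropene is lithiated with t-BuLi to (E)-prop-1-en-1-yllithium F1. F1 adds to 10 to give lithium pentacarbonyl[(2E)-but-2-enoyl]chromate F2. O-methylation with Me3OBF4 then gives pentacarbonyl[(2E)-1-methoxybut-2-en-1-ylidene]chromium F3.
- Benzannulation: an intermolecular Dötz benzannulation of F3 with 7 (THF, 50 °C, then air) follows the normal steric orientation of a terminal alkyne. It should therefore give 2-[(3R)-3,7-dimethyl-3-(triethylsilyloxy)oct-6-en-1-yl]-4-methoxy-6-methylphenol F4, whose free hydroxyl sits on the future C8a between the chain and the methyl group.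
- Ring closure: Tf2O and pyridine give 2-[(3R)-3,7-dimethyl-3-(triethylsilyloxy)oct-6-en-1-yl]-4-methoxy-6-methylphenyl trifluoromethanesulfonate F5. HF·pyridine frees 2-[(3R)-3-hydroxy-3,7-dimethyloct-6-en-1-yl]-4-methoxy-6-methylphenyl trifluoromethanesulfonate F6. An intramolecular Buchwald–Hartwig etherification (Pd(OAc)2, 2-(di-tert-butylphosphino)-1,1'-binaphthyl, Cs2CO3, toluene, 80 °C) forms O1–C8a with the carbinol C–O bond intact and gives (2R)-6-methoxy-2,8-dimethyl-2-(4-methylpent-3-en-1-yl)chroman F7.
- Return: NaSEt in DMF at 130 °C cleaves the methyl ether to 17.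

Step 8 (Proposed new method).
- What may go wrong: the tertiary C2–O1 bond may ionise or eliminate on heating, insertion may occur without CO uptake, or intermolecular insertion may lead to oligomerisation.
- Fallback: this is chromium-free known chemistry that sets out from 3 (generated from 2 as in step 2) and comes back at 18.
- Arene partner: 3-bromo-5-methylphenol is silylated (i-Pr3SiCl, imidazole) to (3-bromo-5-methylphenoxy)triisopropylsilane F8. Bromination para to the oxygen (NBS, MeCN) gives (3,4-dibromo-5-methylphenoxy)triisopropylsilane F9.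
- Coupling: a B-alkyl Suzuki–Miyaura coupling of 3 with F9 (Pd(dppf)Cl2, Cs2CO3, DMF/THF/H2O, 50 °C) should occur at the less hindered and less electron-rich C3–Br bond. The product is {[(3R)-1-[2-bromo-3-methyl-5-(triisopropylsilyloxy)phenyl]-3,7-dimethyloct-6-en-3-yl]oxy}triethylsilane F10.
- Ring closure and return: PPTS in MeOH removes the triethylsilyl group to give (3R)-1-[2-bromo-3-methyl-5-(triisopropylsilyloxy)phenyl]-3,7-dimethyloct-6-en-3-ol F11. Intramolecular Buchwald–Hartwig etherification of the tertiary alcohol (Pd(OAc)2, 2-(di-tert-butylphosphino)-1,1'-binaphthyl, Cs2CO3, toluene, 80 °C) closes the dihydropyran ring with C2 unchanged and gives 18.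

Step 10.
- What may go wrong: conversion may be incomplete, the alcohol may be over-oxidised, or the electron-rich chroman may be oxidised in competition on advanced material.
- Fallback: it sets out from 18 and comes back at 19.
- Sequence: Lemieux–Johnson cleavage of the prenyl alkene (OsO4 cat., NaIO4, 2,6-lutidine, dioxane/H2O) gives 3-[(2S)-2,8-dimethyl-6-(triisopropylsilyloxy)chroman-2-yl]propanal F12. This has the same spatial arrangement at C2; only the descriptor changes. An E-selective Wittig reaction with the stabilised ylide Ph3P=C(CH3)CO2Et (toluene, 80 °C) gives ethyl (2E)-5-[(2R)-2,8-dimethyl-6-(triisopropylsilyloxy)chroman-2-yl]-2-methylpent-2-enoate F13.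
- Return: i-Bu2AlH (CH2Cl2, −78 °C) reduces the ester to 19.

**Further compounds**

F1 | step 7 | (E)-prop-1-en-1-yllithium | C/C=C/[Li]
F2 | step 7 | lithium pentacarbonyl[(2E)-but-2-enoyl]chromate | [Li+].[O-]C(/C=C/C)=[Cr](=C=O)(=C=O)(=C=O)(=C=O)=C=O
F3 | step 7 | pentacarbonyl[(2E)-1-methoxybut-2-en-1-ylidene]chromium | C/C=C/C(OC)=[Cr](=C=O)(=C=O)(=C=O)(=C=O)=C=O
F4 | step 7 | 2-[(3R)-3,7-dimethyl-3-(triethylsilyloxy)oct-6-en-1-yl]-4-methoxy-6-methylphenol | COc1cc(C)c(O)c(CC[C@@](C)(CCC=C(C)C)O[Si](CC)(CC)CC)c1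
F5 | step 7 | 2-[(3R)-3,7-dimethyl-3-(triethylsilyloxy)oct-6-en-1-yl]-4-methoxy-6-methylphenyl trifluoromethanesulfonate | COc1cc(C)c(OS(=O)(=O)C(F)(F)F)c(CC[C@@](C)(CCC=C(C)C)O[Si](CC)(CC)CC)c1
F6 | step 7 | 2-[(3R)-3-hydroxy-3,7-dimethyloct-6-en-1-yl]-4-methoxy-6-methylphenyl trifluoromethanesulfonate | COc1cc(C)c(OS(=O)(=O)C(F)(F)F)c(CC[C@@](C)(CCC=C(C)C)O)c1
F7 | step 7 | (2R)-6-methoxy-2,8-dimethyl-2-(4-methylpent-3-en-1-yl)chroman | CC(C)=CCC[C@]1(C)CCc2cc(OC)cc(C)c2O1
F8 | step 8 | (3-bromo-5-methylphenoxy)triisopropylsilane | Cc1cc(Br)cc(O[Si](C(C)C)(C(C)C)C(C)C)c1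
F9 | step 8 | (3,4-dibromo-5-methylphenoxy)triisopropylsilane | Cc1cc(O[Si](C(C)C)(C(C)C)C(C)C)cc(Br)c1Br
F10 | step 8 | {[(3R)-1-[2-bromo-3-methyl-5-(triisopropylsilyloxy)phenyl]-3,7-dimethyloct-6-en-3-yl]oxy}triethylsilane | CC(C)=CCC[C@@](C)(O[Si](CC)(CC)CC)CCc1cc(O[Si](C(C)C)(C(C)C)C(C)C)cc(C)c1Br
F11 | step 8 | (3R)-1-[2-bromo-3-methyl-5-(triisopropylsilyloxy)phenyl]-3,7-dimethyloct-6-en-3-ol | CC(C)=CCC[C@@](C)(O)CCc1cc(O[Si](C(C)C)(C(C)C)C(C)C)cc(C)c1Br
F12 | step 10 | 3-[(2S)-2,8-dimethyl-6-(triisopropylsilyloxy)chroman-2-yl]propanal | O=CCC[C@]1(C)CCc2cc(O[Si](C(C)C)(C(C)C)C(C)C)cc(C)c2O1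
F13 | step 10 | ethyl (2E)-5-[(2R)-2,8-dimethyl-6-(triisopropylsilyloxy)chroman-2-yl]-2-methylpent-2-enoate | CCOC(=O)/C(C)=C/CC[C@]1(C)CCc2cc(O[Si](C(C)C)(C(C)C)C(C)C)cc(C)c2O1
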